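The rate constants are made up; the flask was simulated.

**The count.** In this flask E, J, J.Q and G together stay at the 1.5 M of E charged, so y counts how much of that charge has passed through the coupling of J with Q.

E 1.5 M; D 2.25 M; time 1.0 h

    D ⇌ Q, rate k1*(cs1 - [Q]) while solid is left; crystals form when [Q] > cs1 (cs1 = 0.81 M, k1 = 8.3 × 10⁻⁴ /s)
    G ⇌ J.Q, rate k2*(cs2 - [J.Q]) while solid is left; crystals form when [J.Q] > cs2 (cs2 = 0.52 M, k2 = 0.012 /s)
    Q → X (k3 = 1.6 × 10⁻⁵ /s)
    J + Q → J.Q (k4 = 4.0 × 10⁻⁴ /M/s)
    E ⇌ J, rate k5*(cs5 - [J]) while solid is left; crystals form when [J] > cs5 (cs5 = 0.89 M, k5 = 0.0018 /s)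
    2 Q → Q2 (k6 = 2.9 × 10⁻⁴ /M/s)

- what is said of J.Q includes G
- two of one species on the left: rate k times its square, two consumed each time
- E, G, D is a solid; its amount is given per volume of the solution
- at the start none of D is in solution
- at the start none of E is in solution
- J means what is dissolved; the solid is not counted in it
- run time (flask): 1.0 h

1. amount of J.Q and G together at 1.0 h, in percent of the E charged
2. concentration of J in solution at 1.0 h, in percent of saturation

**Quick rungs.** I turn the constants into times. J fills towards its solubility in 9.26 min, and Q is fed in 20.1 min, a slower start.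

**Middle rungs.** At solubility, Q pairs off in 35.5 min and couples in 46.8 min. These times are 1.77 and 2.33 times the feed time, so I keep both losses in the balance of Q. Setting feed equal to loss (the steady-state value), with c(J) at its solubility, gives c(Q) = 0.458 M, approached in 9.62 min. The loss to X, with a half-life of 12 h, is slow beside the run. That balance draws D at 1.05 M/h, against 2.25 M charged.

**Yield rung.** My plateau yield rate is the coupling constant times c(J) at solubility times that steady c(Q), divided by the E charged: 0.391 /h. The two fillings cost a lag of 14.2 min, so I reckon y at 29.9%. That is 0.449 M of J.Q, below its solubility of 0.52 M, so I expect no G by then. The balance of J gives sat = 90.8%; since c(J) falls short of solubility, my y is a high figure.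

**The forecast.** It says y = 28.1% and sat = 91%, and its approach is to “Treat Q and J as relaxing quickly to quasi-steady values”. Its y is lower than mine.

**The flask.** This flask gives y = 28.2% and sat = 90.6%. Its J.Q and G went from 10.4% at 0.500 h to that y, a late slope of 0.356 /h, under my plateau yield rate. For the neighbour charged with 0.90 M of E, the same rate becomes 0.652 /h and, after the same lag, predicts 49.8%. That neighbour gives 41.1%, with solid E at 0% and J at 58.9% of its charge.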